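The target is natural (−)-epigallocatechin 3-O-gallate with methyl groups on the two meta oxygens of its acyl ring, so the route rests on one disconnection: the O3''–CH3 and O5''–CH3 bonds. A tea Mg2+-dependent O-methyltransferase forms both bonds in one pot on the unprotected ester, the methyl groups coming from the sulfonium of S-adenosyl-L-methionine. The step exploits galloyl ring D: its vicinal O3''/O4'' pair, and after the first transfer the O4''/O5'' pair, chelates the metal and presents the meta oxygen to the donor, while rotation about the C1''–C4'' axis makes O3'' and O5'' equivalent. The precursor is the purchased (2R,3R) ester, eight free phenols, both stereocentres in place.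

Key step: step 1

Remark on the cofactor structure: the sulfonium sulfur of S-adenosyl-L-methionine is a stereocentre, and only the (S)-sulfonium epimer is accepted by methyltransferases. Compound 2 is therefore drawn with that configuration. Two molecules are consumed per molecule of product, and the excess is reckoned on the active epimer because commercial salts contain some (R)-sulfonium epimer.

Remark on the precursor: the ester is used unprotected, since any phenol protection would first have to tell the B-ring pyrogallol from the D-ring pyrogallol, which is the same problem as the methylation itself.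

Remark on the catalyst: the recombinant tea enzyme (His-tagged, expressed in E. coli, purified on Ni-NTA) is assumed to be prepared separately and is not counted as a step. No cofactor regeneration is built in; 2 is used stoichiometrically in excess.

Ring labels: A = the 5,7-dihydroxy benzo ring, C = the pyran ring (C2, C3, C4), B = the 3',4',5'-trihydroxyphenyl ring on C2, D = the galloyl ring (doubly primed locants).

Step 1
Reactants: 1 (−)-epigallocatechin 3-O-gallate; 2 S-adenosyl-L-methionine, (S)-sulfonium epimer (two molecules consumed)
Product: 4 (−)-epigallocatechin 3-O-(3,5-di-O-methylgallate), via 3''-O-methyl monoether 3 (not isolated)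
Conditions: recombinant tea (Camellia sinensis) Mg2+-dependent catechol-type O-methyltransferase (caffeoyl-CoA OMT family), 2 (4 equiv of active epimer, commercial salt, two portions, pH readjusted), MgCl2, sodium ascorbate, degassed HEPES pH 7.2, N2, 30 °C, 16–24 h; then pH 3, EtOAc extraction, preparative C18 HPLC (MeCN/H2O/HCO2H)
Reagents that add atoms: S-adenosyl-L-methionine (compound 2, donor of both CH3 groups), C[S@@+](CC[C@@H](C(=O)[O-])N)C[C@@H]1[C@H]([C@H]([C@@H](O1)N2C=NC3=C(N=CN=C32)N)O)O
Why: This is an enzymatic SAM-dependent O-methylation of the cation-dependent catechol O-methyltransferase type: the O3''/O4'' diol of ring D binds the active-site Mg2+, an active-site base takes the proton of the meta hydroxyl, and the resulting phenoxide displaces S-adenosyl-L-homocysteine from the S-methyl carbon of 2 in an in-line SN2 transfer to give monoether 3. In 3 the O4''/O5'' pair remains a free catechol, so 3 should bind again with ring D turned about its C1''–C4'' axis and take the second methyl group at O5'' to give 4. The closest known reaction is the methylation of the galloyl hydroxyls of galloylated tea catechins by this enzyme family, which is known to deliver both the 3''-methyl and the 3'',5''-dimethyl ethers of this ester. No ring is closed and no stereocentre is formed; C2 and C3 stay (2R,3R), and near-neutral pH at 30 °C under nitrogen with ascorbate should suppress C2 epimerisation, autoxidation of the pyrogallol rings and ester hydrolysis. The step needs site selectivity for O3'' and O5'' over O4'', over the B-ring oxygens O3'/O4'/O5' and over the A-ring oxygens O5/O7; it should follow from the meta preference of this enzyme family for a metal-bound catechol, from the ester carbonyl that makes ring D a caffeoyl-like acyl unit fitting the active site better than ring B, and from the resorcinol pattern of ring A, which cannot chelate the metal. Residual 3, the 4''-methyl isomer and any B-ring ethers should separate on reversed phase, where each added methyl group lengthens retention.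

Compound list
1 | (−)-epigallocatechin 3-O-gallate; (2R,3R)-5,7-dihydroxy-2-(3,4,5-trihydroxyphenyl)chroman-3-yl 3,4,5-trihydroxybenzoate, 2,3-cis | O=C(O[C@@H]1Cc2c(O)cc(O)cc2O[C@@H]1c1cc(O)c(O)c(O)c1)c1cc(O)c(O)c(O)c1 | starting material
2 | S-adenosyl-L-methionine, inner salt; (S) at sulfur, (S) at the α-carbon, β-D-ribofuranosyl adenine | C[S@@+](CC[C@@H](C(=O)[O-])N)C[C@@H]1[C@H]([C@H]([C@@H](O1)N2C=NC3=C(N=CN=C32)N)O)O | starting material
3 | (−)-epigallocatechin 3-O-(3-O-methylgallate); (2R,3R)-5,7-dihydroxy-2-(3,4,5-trihydroxyphenyl)chroman-3-yl 3,4-dihydroxy-5-methoxybenzoate | COc1cc(C(=O)O[C@@H]2Cc3c(O)cc(O)cc3O[C@@H]2c2cc(O)c(O)c(O)c2)cc(O)c1O | intermediate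
4 | (−)-epigallocatechin 3-O-(3,5-di-O-methylgallate); (2R,3R)-5,7-dihydroxy-2-(3,4,5-trihydroxyphenyl)chroman-3-yl 4-hydroxy-3,5-dimethoxybenzoate | COc1cc(C(=O)O[C@@H]2Cc3c(O)cc(O)cc3O[C@@H]2c2cc(O)c(O)c(O)c2)cc(OC)c1O | target

Total step count: 1
Longest linear sequence: 1 step

Steps most likely to fail: the route has a single step, so the ranking has one entry.

Step 1. Three processes may spoil it:
- the reaction may stall after the first methyl transfer, through inhibition by the spent cofactor or weak rebinding of 3;
- methyl transfer may go to O4'' or to the B-ring oxygens, giving poor site selectivity;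
- the polyphenol may be lost by oxidation or C2 epimerisation during the long incubation.

Fallback (exchange of the whole acyl group by known chemistry in place of late methylation): setting out from 1, tannase (tannin acyl hydrolase, citrate buffer pH 5, 37 °C) would cleave the gallate ester to give (−)-epigallocatechin F1. Benzyl bromide and K2CO3 in DMF under argon would etherify the five phenols and leave the hindered axial 3-OH free, giving 5,7,3',4',5'-penta-O-benzyl-(−)-epigallocatechin F2. Steglich esterification (DCC, DMAP, CH2Cl2) with purchased 4-benzyloxy-3,5-dimethoxybenzoic acid would give 5,7,3',4',5'-penta-O-benzyl-(−)-epigallocatechin 3-O-(4-O-benzyl-3,5-di-O-methylgallate) F3. Hydrogenolysis of the six benzyl ethers (H2, Pd(OH)2/C, THF/MeOH) would then come back to the route at 4. Neither stereocentre is touched, and the methyl pattern is fixed by the purchased acid.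

Further compounds
F1 | step 1 | (−)-epigallocatechin, (2R,3R) | O[C@@H]1Cc2c(O)cc(O)cc2O[C@@H]1c1cc(O)c(O)c(O)c1
F2 | step 1 | 5,7,3',4',5'-penta-O-benzyl-(−)-epigallocatechin, (2R,3R) | O[C@@H]1Cc2c(OCc3ccccc3)cc(OCc3ccccc3)cc2O[C@@H]1c1cc(OCc2ccccc2)c(OCc2ccccc2)c(OCc2ccccc2)c1
F3 | step 1 | 5,7,3',4',5'-penta-O-benzyl-(−)-epigallocatechin 3-O-(4-O-benzyl-3,5-di-O-methylgallate), (2R,3R) | COc1cc(C(=O)O[C@@H]2Cc3c(OCc4ccccc4)cc(OCc4ccccc4)cc3O[C@@H]2c2cc(OCc3ccccc3)c(OCc3ccccc3)c(OCc3ccccc3)c2)cc(OC)c1OCc1ccccc1
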